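The plan treats ring A of the spiroketal (O1–C2–C3–C4–C5, spiro numbering) as a Baeyer–Villiger-expanded cyclobutanone: C2 and C5 are bridged by O1 on one side and by the C3–C4 ethano unit on the other, so removing O1 leaves a four-carbon ring. That ring is made in one operation by [2+2] cycloaddition of ethylene (C3–C4) to a chiral keteniminium ion (C5=C2) generated from an 8-bromooctanamide. This forms C2–C3 and C4–C5 together and sets C2. Oxygen insertion with retention gives the γ-lactone, ring B is added as a γ-silyloxy alkyllithium with spiroketalisation, and the phthalide is built last by asymmetric aldehyde alkylation and carbonylative lactonisation.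

Key step: step 2

Remark (numbering): ring A = O1–C2–C3–C4–C5 (carries the hexyl tether at C2), ring B = C5–O6–C7–C8–C9 (carries the methyl at C7). The target is (3R) at the phthalide and (2S,5R,7S) at the spiroketal.
Remark (auxiliary): the enantiomer of the amine is chosen to induce the (S) configuration at the cyclobutanone α-carbon in step 2.
Assumption (spiro centre): C5 of a 1,6-dioxaspiro[4.4]nonane has little intrinsic bias, so the acid-mediated closure in step 6 is expected to give the (5R) compound together with its (5S) epimer; the two are separated by chromatography and the (5S) epimer is resubjected to the same acid conditions.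
Assumption (ligand sense): the (R)-configured ligand in step 8 is taken to deliver the alkyl group to the Re face of the aldehyde; if the sense proves opposite, the (S)-ligand is used.

Step 1
Reactants: 1 8-bromooctanoic acid; 2 trans-2,5-dimethylpyrrolidine of the required handedness
Product: 4 8-bromo-1-(trans-2,5-dimethylpyrrolidin-1-yl)octan-1-one, via 8-bromooctanoyl chloride 3 (not isolated)
Conditions: (COCl)2, cat. DMF, CH2Cl2, 0 °C to rt; then 2, Et3N, CH2Cl2, 0 °C to rt
Reagents that add atoms: none
Why: Acid chloride formation and N-acylation of the secondary amine are far faster than N-alkylation by the primary bromide, and no stereocentre is formed or touched.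

Step 2
Reactants: 4 8-bromo-1-(trans-2,5-dimethylpyrrolidin-1-yl)octan-1-one; 5 ethylene
Product: 8 (2S)-2-(6-bromohexyl)cyclobutan-1-one, via keteniminium triflate 6 (not isolated), via cyclobutaniminium triflate 7 (not isolated)
Conditions: Tf2O, 2-fluoropyridine, ClCH2CH2Cl, −20 °C; ethylene (10 bar), rt to 60 °C; then aq. NaHCO3, 0 °C to rt; 8 used at once
Reagents that add atoms: water (O)
Why: Tf2O activates the amide oxygen and 2-fluoropyridine removes the α-proton to give aldoketeniminium ion 6, whose central carbon (future C5) is attacked by ethylene while the α-carbon (future C2) closes onto the other ethylene carbon in an asynchronous thermal [2+2] cycloaddition, and the resulting iminium 7 is hydrolysed to the ketone. The closest known reaction type is the Ghosez keteniminium–olefin [2+2] cycloaddition, which is established for ethylene and, in auxiliary-controlled form, for amides of twofold-symmetric 2,5-disubstituted pyrrolidines. The four-membered ring is closed by this intermolecular [2+2] mode, so both new bonds (C2–C3 and C4–C5 of the later ring A) arise in the same operation. The single new stereocentre C2 is controlled by the auxiliary: ethylene should approach the C=N π face on the side of the α-hydrogen and ring closure should occur in the quadrant not occupied by a pyrrolidine methyl group, so the amine enantiomer decides the sense. The step needs facial selectivity and configurational stability of the α-centre, secured by the twofold axis of the auxiliary (a single keteniminium geometry) and by cold buffered hydrolysis with immediate use of 8, and it needs chemoselectivity, secured because 4 has no alkene, arene or basic site and its primary bromide is inert, while ethylene under pressure outcompetes self-condensation.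

Step 3
Reactants: 8 (2S)-2-(6-bromohexyl)cyclobutan-1-one
Product: 9 (5S)-5-(6-bromohexyl)oxolan-2-one
Conditions: mCPBA, NaHCO3, CH2Cl2, 0 °C
Reagents that add atoms: mCPBA (OOC(=O)c1cccc(Cl)c1)
Why: Baeyer–Villiger oxidation of the strained ketone, in which the more substituted α-carbon C2 migrates to oxygen with retention, so the (S)-centre of 8 becomes the (S)-carbinol centre of 9 and O1 is placed between C2 and C5.

Step 4
Reactants: 10 (3S)-butane-1,3-diol
Product: 11 (2S)-4-iodobutan-2-ol
Conditions: I2, PPh3, imidazole, CH2Cl2, 0 °C
Reagents that add atoms: iodine (II)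
Why: Appel-type (Garegg–Samuelsson) iodination displaces the less hindered primary alkoxyphosphonium ion by SN2 much faster than the secondary one, so the (S)-carbinol centre is carried over unchanged.

Step 5
Reactants: 11 (2S)-4-iodobutan-2-ol
Product: 12 tert-butyl{[(2S)-4-iodobutan-2-yl]oxy}dimethylsilane
Conditions: TBSOTf, 2,6-lutidine, CH2Cl2, −78 to 0 °C
Reagents that add atoms: TBSOTf (CC(C)(C)[Si](C)(C)OS(=O)(=O)C(F)(F)F)
Why: O-silylation with a silyl triflate and a hindered, non-nucleophilic pyridine base is fast at low temperature and neither displaces the primary iodide nor touches the carbinol configuration.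

Step 6
Reactants: 12 tert-butyl{[(2S)-4-iodobutan-2-yl]oxy}dimethylsilane; 9 (5S)-5-(6-bromohexyl)oxolan-2-one
Product: 15 (2S,5R,7S)-2-(6-bromohexyl)-7-methyl-1,6-dioxaspiro[4.4]nonane, via alkyllithium 13 (not isolated), via hydroxy ketone 14 (not isolated)
Conditions: 12, t-BuLi (2 equiv per 12), Et2O–pentane, −78 °C; then 9, −78 °C; AcOH; then CSA (cat.), MeOH, rt; chromatography
Reagents that add atoms: none
Why: Iodine–lithium exchange gives primary alkyllithium 13, which adds once to the lactone at −78 °C because the lithium hemiketalate does not collapse, and acid then removes the silyl group and closes both rings by dehydrative spiroketalisation; C2 and C7 come unchanged from 9 and 12, whereas the spiro centre C5 is set under thermodynamic control without strong bias, so (5R)-15 should be separated by chromatography from its (5S) epimer, which is returned to the same acid conditions.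

Step 7
Reactants: 16 3,5-dimethoxybenzaldehyde
Product: 17 2-bromo-3,5-dimethoxybenzaldehyde
Conditions: NBS, MeCN, 0 °C to rt
Reagents that add atoms: NBS (BrN1C(=O)CCC1=O)
Why: Electrophilic aromatic bromination occurs at C2, which is ortho to one methoxy group and para to the other and not para to the deactivating formyl group, in preference to the more hindered C4 between the two methoxy groups.

Step 8
Reactants: 15 (2S,5R,7S)-2-(6-bromohexyl)-7-methyl-1,6-dioxaspiro[4.4]nonane; 17 2-bromo-3,5-dimethoxybenzaldehyde
Product: 20 (1R)-1-(2-bromo-3,5-dimethoxyphenyl)-7-[(2S,5R,7S)-7-methyl-1,6-dioxaspiro[4.4]nonan-2-yl]heptan-1-ol, via Grignard reagent 18 (not isolated), via alkyltitanium triisopropoxide 19 (not isolated)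
Conditions: Mg, Et2O, rt; Ti(OiPr)4, CH2Cl2, −78 °C; then 17, (R)-3-(3,5-diphenylphenyl)-H8-BINOL (2 mol%), Ti(OiPr)4, CH2Cl2, 0 °C; H2O quench
Reagents that add atoms: none
Why: The Grignard reagent is transmetalated to alkyltitanium 19, which adds to the aldehyde under catalysis by the titanium complex of the (R)-configured 3-aryl-H8-BINOL (catalytic enantioselective 1,2-addition of a Grignard-derived alkyltitanium reagent), the ligand directing the alkyl group to the Re face to set the (R)-carbinol by reagent control, since the spiroketal stereocentres are remote, while the aryl bromide and the ketal are inert.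

Step 9
Reactants: 20 (1R)-1-(2-bromo-3,5-dimethoxyphenyl)-7-[(2S,5R,7S)-7-methyl-1,6-dioxaspiro[4.4]nonan-2-yl]heptan-1-ol
Product: 21 (3R)-5,7-dimethoxy-3-{6-[(2S,5R,7S)-7-methyl-1,6-dioxaspiro[4.4]nonan-2-yl]hexyl}-2-benzofuran-1(3H)-one
Conditions: Pd(OAc)2 (5 mol%), Xantphos, CO (1 atm), K2CO3, toluene, 100 °C
Reagents that add atoms: carbon monoxide ([C-]#[O+])
Why: Palladium-catalysed carbonylative lactonisation, in which zerovalent palladium inserts into the aryl C–Br bond, CO insertion gives an acylpalladium species and the neighbouring secondary hydroxyl captures it to close the phthalide, with no bond to a stereocentre broken and base-only conditions that leave the spiroketal untouched.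

Compound list
1 | 8-bromooctanoic acid | OC(=O)CCCCCCCBr | starting material
2 | trans-2,5-dimethylpyrrolidine (auxiliary configuration not encoded in the SMILES of 2, 4, 6 and 7) | CC1CCC(C)N1 | starting material
3 | 8-bromooctanoyl chloride | ClC(=O)CCCCCCCBr | intermediate
4 | 8-bromo-1-(trans-2,5-dimethylpyrrolidin-1-yl)octan-1-one | O=C(CCCCCCCBr)N1C(C)CCC1C | intermediate
5 | ethylene | C=C | starting material
6 | 1-(8-bromooct-1-en-1-ylidene)-trans-2,5-dimethylpyrrolidin-1-ium trifluoromethanesulfonate (keteniminium triflate) | BrCCCCCCC=C=[N+]1C(C)CCC1C.[O-]S(=O)(=O)C(F)(F)F | intermediate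
7 | 1-[(2S)-2-(6-bromohexyl)cyclobutylidene]-trans-2,5-dimethylpyrrolidin-1-ium trifluoromethanesulfonate (cyclobutaniminium triflate) | BrCCCCCC[C@H]1CCC1=[N+]1C(C)CCC1C.[O-]S(=O)(=O)C(F)(F)F | intermediate
8 | (2S)-2-(6-bromohexyl)cyclobutan-1-one | BrCCCCCC[C@H]1CCC1=O | intermediate
9 | (5S)-5-(6-bromohexyl)oxolan-2-one | O=C1CC[C@H](CCCCCCBr)O1 | intermediate
10 | (3S)-butane-1,3-diol | OCC[C@H](C)O | starting material
11 | (2S)-4-iodobutan-2-ol | ICC[C@H](C)O | intermediate
12 | tert-butyl{[(2S)-4-iodobutan-2-yl]oxy}dimethylsilane | ICC[C@H](C)O[Si](C)(C)C(C)(C)C | intermediate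
13 | {(3S)-3-[(tert-butyldimethylsilyl)oxy]butyl}lithium | [Li]CC[C@H](C)O[Si](C)(C)C(C)(C)C | intermediate
14 | (2S,8S)-14-bromo-2-[(tert-butyldimethylsilyl)oxy]-8-hydroxytetradecan-5-one (in equilibrium with its cyclic hemiketal) | BrCCCCCC[C@H](O)CCC(=O)CC[C@H](C)O[Si](C)(C)C(C)(C)C | intermediate
15 | (2S,5R,7S)-2-(6-bromohexyl)-7-methyl-1,6-dioxaspiro[4.4]nonane | BrCCCCCC[C@H]1CC[C@@]2(CC[C@H](C)O2)O1 | intermediate
16 | 3,5-dimethoxybenzaldehyde | COc1cc(OC)cc(C=O)c1 | starting material
17 | 2-bromo-3,5-dimethoxybenzaldehyde | COc1cc(OC)c(Br)c(C=O)c1 | intermediate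
18 | {6-[(2S,5R,7S)-7-methyl-1,6-dioxaspiro[4.4]nonan-2-yl]hexyl}magnesium bromide | Br[Mg]CCCCCC[C@H]1CC[C@@]2(CC[C@H](C)O2)O1 | intermediate
19 | {6-[(2S,5R,7S)-7-methyl-1,6-dioxaspiro[4.4]nonan-2-yl]hexyl}tri(propan-2-yloxy)titanium | CC(C)O[Ti](OC(C)C)(OC(C)C)CCCCCC[C@H]1CC[C@@]2(CC[C@H](C)O2)O1 | intermediate
20 | (1R)-1-(2-bromo-3,5-dimethoxyphenyl)-7-[(2S,5R,7S)-7-methyl-1,6-dioxaspiro[4.4]nonan-2-yl]heptan-1-ol | COc1cc(OC)c(Br)c(c1)[C@H](O)CCCCCC[C@H]1CC[C@@]2(CC[C@H](C)O2)O1 | intermediate
21 | (3R)-5,7-dimethoxy-3-{6-[(2S,5R,7S)-7-methyl-1,6-dioxaspiro[4.4]nonan-2-yl]hexyl}-2-benzofuran-1(3H)-one | COc1cc(OC)c2c(c1)[C@@H](CCCCCC[C@H]1CC[C@@]3(CC[C@H](C)O3)O1)OC2=O | target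

Total step count: 9. Longest linear sequence: 6 steps (steps 1, 2, 3, 6, 8, 9, from 8-bromooctanoic acid).

Steps most likely to fail

Step 2. Insufficient facial discrimination in the ring-closing C2–C3 bond formation, or loss of configuration at the α-carbon through enamine formation while the hindered iminium is hydrolysed, would erode the enantiopurity of 8 and lead to C2-epimeric material once ring B is attached. The fallback installs the C2 oxygen by organocatalysis and then extends by two carbons; it sets out from 1 and returns at 9. Borane reduction of 1 (BH3·SMe2, THF) should give 8-bromooctan-1-ol F1, which is oxidised (TEMPO, PhI(OAc)2, CH2Cl2) to 8-bromooctanal F2. D-Proline-catalysed α-aminoxylation with nitrosobenzene, followed in the same flask by Horner–Wadsworth–Emmons olefination (triethyl phosphonoacetate, LiCl, DBU), should give ethyl (2E,4S)-10-bromo-4-[(phenylamino)oxy]dec-2-enoate F3. Hydrogenation (H2, Pd/C, EtOAc) saturates the alkene and cleaves the N–O bond to ethyl (4S)-10-bromo-4-hydroxydecanoate F4, which lactonises (PPTS, toluene, 60 °C) to 9.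

Step 8. Incomplete enantiofacial control in the alkyl transfer, or sluggish transmetalation that lets the uncatalysed addition compete, would leave the C1 epimer of the carbinol, and this could hardly be removed because the stereocentres are far apart. The fallback separates bond formation from stereocontrol; it sets out from 15 and 17 and returns at 20. Grignard reagent 18 is added to 17 without a chiral catalyst (THF, −78 °C) to give (1RS)-1-(2-bromo-3,5-dimethoxyphenyl)-7-[(2S,5R,7S)-7-methyl-1,6-dioxaspiro[4.4]nonan-2-yl]heptan-1-ol F5. Dess–Martin oxidation buffered with NaHCO3 should give 1-(2-bromo-3,5-dimethoxyphenyl)-7-[(2S,5R,7S)-7-methyl-1,6-dioxaspiro[4.4]nonan-2-yl]heptan-1-one F6. Corey–Bakshi–Shibata reduction with the (S)-methyl oxazaborolidine and BH3·SMe2 (THF, −20 °C), with the ortho-bromoaryl group as the large substituent, should then deliver 20.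

Step 6. Attack of residual t-BuLi or of the alkyllithium on the primary bromide (exchange or coupling) and a second addition to the lactone would consume 9; in addition, the spiro centre equilibrates without strong bias, so part of the material must be recycled through the acid conditions. The fallback uses a softer sp-carbon nucleophile followed by reduction; it sets out from 9 and returns at 14. tert-Butyl{[(2S)-but-3-yn-2-yl]oxy}dimethylsilane F7 (from commercial (S)-but-3-yn-2-ol, TBSCl, imidazole) is lithiated (n-BuLi, THF, −78 °C) and added once to 9 to give (2S,8S)-14-bromo-2-[(tert-butyldimethylsilyl)oxy]-8-hydroxytetradec-3-yn-5-one F8 (as its hemiketal). Hydrogenation (H2, Pd/C, EtOAc) should give 14, which is spiroketalised with CSA in MeOH as in step 6 to 15, with the same chromatographic separation and acid recycling at the spiro centre.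

Further compounds
F1 | step 2 | 8-bromooctan-1-ol | OCCCCCCCCBr
F2 | step 2 | 8-bromooctanal | O=CCCCCCCCBr
F3 | step 2 | ethyl (2E,4S)-10-bromo-4-[(phenylamino)oxy]dec-2-enoate | CCOC(=O)/C=C/[C@@H](ONc1ccccc1)CCCCCCBr
F4 | step 2 | ethyl (4S)-10-bromo-4-hydroxydecanoate | CCOC(=O)CC[C@@H](O)CCCCCCBr
F5 | step 8 | (1RS)-1-(2-bromo-3,5-dimethoxyphenyl)-7-[(2S,5R,7S)-7-methyl-1,6-dioxaspiro[4.4]nonan-2-yl]heptan-1-ol | COc1cc(OC)c(Br)c(c1)C(O)CCCCCC[C@H]1CC[C@@]2(CC[C@H](C)O2)O1
F6 | step 8 | 1-(2-bromo-3,5-dimethoxyphenyl)-7-[(2S,5R,7S)-7-methyl-1,6-dioxaspiro[4.4]nonan-2-yl]heptan-1-one | COc1cc(OC)c(Br)c(c1)C(=O)CCCCCC[C@H]1CC[C@@]2(CC[C@H](C)O2)O1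
F7 | step 6 | tert-butyl{[(2S)-but-3-yn-2-yl]oxy}dimethylsilane | C#C[C@H](C)O[Si](C)(C)C(C)(C)C
F8 | step 6 | (2S,8S)-14-bromo-2-[(tert-butyldimethylsilyl)oxy]-8-hydroxytetradec-3-yn-5-one | BrCCCCCC[C@H](O)CCC(=O)C#C[C@H](C)O[Si](C)(C)C(C)(C)C
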